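**Strategy.** Each half of the target hides a coumarin: the phenol oxygen (O1), the aromatic carbon bearing it (C8a), the adjacent ring carbon carrying the side chain (C4a), the benzylic stereocentre (C4) and the next two chain carbons (C3, C2). Both benzylic C–CH3 bonds are therefore disconnected, which leads back to the achiral, symmetric 7,7′-dimethyl-6,6′-bicoumarin 5. One catalytic, ligand-controlled double 1,4-addition of a methyl Grignard reagent to the two lactone enoates forms both methyl–C4 bonds and both S stereocentres at once; no ring is formed. The lactones then act as masked phenols and three-carbon handles for extension to the 6-methylhept-5-en-2-yl arms.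

Key step: step 3

Assumption: the biaryl axis (one methyl and one hydrogen ortho on each ring) rotates freely at room temperature, so only the two benzylic centres need control; the ligand antipode that gives 4S is to be identified in a trial on 7-methylcoumarin, both antipodes being commercial.

**Step 1**
Reactants: 1 4-bromo-3-methylphenol; 2 DL-malic acid
Product: 3 6-bromo-7-methyl-2H-chromen-2-one
Conditions: conc. H2SO4, 110–120 °C; then ice-water
Reagents that add atoms: none
Why: Von Pechmann condensation, in which hot sulfuric acid turns malic acid into formylacetic acid (loss of CO and water) that attacks the phenol at the free position ortho to OH and para to the methyl group (the other ortho site is flanked by OH and CH3) and then lactonises.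

**Step 2**
Reactants: 3 6-bromo-7-methyl-2H-chromen-2-one (two molecules)
Product: 5 7,7′-dimethyl-2H,2′H-[6,6′-bichromene]-2,2′-dione, via pinacol boronate 4 (not isolated)
Conditions: B2pin2 (0.55 equiv), PdCl2(dppf) (5 mol %), KOAc, 1,4-dioxane, 90 °C; then 2 M aq K2CO3, 90 °C
Reagents that add atoms: none
Why: Miyaura borylation converts about half of the aryl bromide into boronate 4, and the added aqueous carbonate then starts Suzuki–Miyaura coupling of 4 with the remaining bromide in the same pot, both reactions being well established for 6-halocoumarins and for partners with a single ortho substituent.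

**Step 3**
Reactants: 5 7,7′-dimethyl-2H,2′H-[6,6′-bichromene]-2,2′-dione
Product: 7 (4S,4′S)-4,4′,7,7′-tetramethyl-[6,6′-bichromane]-2,2′-dione, via bis(bromomagnesium) lactone enolate 6 (not isolated)
Conditions: MeMgBr (3–4 equiv, slow addition), CuBr·SMe2 (10 mol %), rev-Josiphos-type ligand 1-[2-(dicyclohexylphosphino)ferrocenyl]ethyldiphenylphosphine (12 mol %, antipode giving 4S), CH2Cl2, −72 °C; quench with 1 M HCl at −72 °C
Reagents that add atoms: methylmagnesium bromide, C[Mg]Br
Why: Copper-catalysed asymmetric conjugate addition of a Grignard reagent, in which the ligated Cu(I)–methyl species π-complexes the C3=C4 bond of a lactone, adds oxidatively to give a C4-bound Cu(III) species and eliminates reductively to form the C4–CH3 bond, leaving magnesium enolate 6 that is protonated in the cold acidic quench. The closest known reaction type is the Cu/ferrocenyl-diphosphine-catalysed addition of alkyl Grignard reagents to coumarins, used here twice in one molecule and with the least reactive (methyl) reagent, hence the raised catalyst loading and slow addition. No ring is closed, so no mode of closure applies. Each new stereocentre (C4 and C4′) is set by the catalyst alone, and the two lactones, insulated by the twisted biaryl, should react independently. The step needs 1,4- over 1,2-addition, which the planar lactone enoate, copper catalysis and a low concentration of free Grignard reagent at low temperature secure, and it needs the enolate to stay closed (no ketene-forming ring opening), which holding −72 °C until the quench secures. Because two independent selections are made, a wrong-face event should end up mainly in the meso (4R,4′S) diastereomer, to be removed by crystallisation or chromatography, so the (4S,4′S) product should be enriched beyond the selectivity of a single addition.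

**Step 4**
Reactants: 7 (4S,4′S)-4,4′,7,7′-tetramethyl-[6,6′-bichromane]-2,2′-dione
Product: 9 dimethyl (3S,3′S)-3,3′-(4,4′-dimethoxy-6,6′-dimethyl-[1,1′-biphenyl]-3,3′-diyl)dibutanoate, via dipotassium bis(phenoxide) dimethyl ester 8 (not isolated)
Conditions: MeI (6 equiv), K2CO3 (6 equiv), acetone–MeOH 1:1, reflux
Reagents that add atoms: methanol, CO; iodomethane, CI
Why: Base-mediated methanolysis (transesterification) of the aryl-ester lactones gives the methyl ester phenoxides 8 reversibly, and Williamson O-methylation by iodomethane traps them irreversibly, while the stereocentre, now β to the ester, is not enolisable and keeps its configuration.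

**Step 5**
Reactants: 9 dimethyl (3S,3′S)-3,3′-(4,4′-dimethoxy-6,6′-dimethyl-[1,1′-biphenyl]-3,3′-diyl)dibutanoate
Product: 10 (3S,3′S)-3,3′-(4,4′-dimethoxy-6,6′-dimethyl-[1,1′-biphenyl]-3,3′-diyl)bis(butan-1-ol)
Conditions: LiAlH4, THF, 0 °C to rt; aqueous NaOH work-up
Reagents that add atoms: none
Why: Standard hydride reduction of methyl esters to primary alcohols, to which aryl methyl ethers and the remote benzylic stereocentres are inert.

**Step 6**
Reactants: 10 (3S,3′S)-3,3′-(4,4′-dimethoxy-6,6′-dimethyl-[1,1′-biphenyl]-3,3′-diyl)bis(butan-1-ol)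
Product: 11 (3S,3′S)-(4,4′-dimethoxy-6,6′-dimethyl-[1,1′-biphenyl]-3,3′-diyl)bis(butane-3,1-diyl) bis(4-methylbenzenesulfonate)
Conditions: TsCl (3 equiv), Et3N (4 equiv), DMAP (cat.), CH2Cl2, 0 °C to rt
Reagents that add atoms: 4-toluenesulfonyl chloride, Cc1ccc(cc1)S(=O)(=O)Cl
Why: Standard sulfonylation (tosylation) of primary alcohols, which is safe here because the phenol oxygens are capped as methyl ethers and cannot close chromans by intramolecular O-alkylation.

**Step 7**
Reactants: 11 bis(4-methylbenzenesulfonate) of diol 10; 12 2-methylprop-1-enylmagnesium bromide (commercial 0.5 M solution in THF)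
Product: 13 4,4′-dimethoxy-2,2′-dimethyl-5,5′-bis[(2S)-6-methylhept-5-en-2-yl]-1,1′-biphenyl
Conditions: 12 (6 equiv), CuI (20 mol %), THF, −30 °C to rt
Reagents that add atoms: none
Why: Copper-catalysed sp3–sp2 cross-coupling of a primary alkyl tosylate with an alkenyl Grignard reagent (Kochi/Fouquet–Schlosser type, SN2 displacement by an alkenylcuprate) installs both trisubstituted alkenes, and the reacting carbon is two atoms away from the stereocentre, whose configuration is therefore untouched.

**Step 8**
Reactants: 13 4,4′-dimethoxy-2,2′-dimethyl-5,5′-bis[(2S)-6-methylhept-5-en-2-yl]-1,1′-biphenyl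
Product: 14 2,2′-dimethyl-5,5′-bis[(2S)-6-methylhept-5-en-2-yl]-[1,1′-biphenyl]-4,4′-diol (target)
Conditions: NaSEt (10 equiv), DMF, 130 °C; then 1 M HCl, 0 °C
Reagents that add atoms: none
Why: Thiolate demethylation, an SN2 attack of ethanethiolate on the O–CH3 carbon of each aryl methyl ether, is non-acidic and so leaves the acid-sensitive trisubstituted alkenes and the benzylic stereocentres untouched.

**Compound list**

1 | 4-bromo-3-methylphenol | Cc1cc(O)ccc1Br | starting material
2 | DL-malic acid (2-hydroxybutanedioic acid) | OC(CC(=O)O)C(=O)O | starting material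
3 | 6-bromo-7-methyl-2H-chromen-2-one | Cc1cc2OC(=O)C=Cc2cc1Br | intermediate
4 | 7-methyl-6-(4,4,5,5-tetramethyl-1,3,2-dioxaborolan-2-yl)-2H-chromen-2-one | Cc1cc2OC(=O)C=Cc2cc1B1OC(C)(C)C(C)(C)O1 | intermediate
5 | 7,7′-dimethyl-2H,2′H-[6,6′-bichromene]-2,2′-dione | Cc1cc2OC(=O)C=Cc2cc1-c1cc2C=CC(=O)Oc2cc1C | intermediate
6 | (4S,4′S)-2,2′-bis[(bromomagnesio)oxy]-4,4′,7,7′-tetramethyl-4H,4′H-6,6′-bichromene (magnesium enolate) | Cc1cc2OC(O[Mg]Br)=C[C@H](C)c2cc1-c1cc2[C@@H](C)C=C(O[Mg]Br)Oc2cc1C | intermediate
7 | (4S,4′S)-4,4′,7,7′-tetramethyl-[6,6′-bichromane]-2,2′-dione | Cc1cc2OC(=O)C[C@H](C)c2cc1-c1cc2[C@@H](C)CC(=O)Oc2cc1C | intermediate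
8 | dipotassium salt of dimethyl (3S,3′S)-3,3′-(4,4′-dihydroxy-6,6′-dimethyl-[1,1′-biphenyl]-3,3′-diyl)dibutanoate | COC(=O)C[C@H](C)c1cc(-c2cc([C@@H](C)CC(=O)OC)c([O-])cc2C)c(C)cc1[O-].[K+].[K+] | intermediate
9 | dimethyl (3S,3′S)-3,3′-(4,4′-dimethoxy-6,6′-dimethyl-[1,1′-biphenyl]-3,3′-diyl)dibutanoate | COC(=O)C[C@H](C)c1cc(-c2cc([C@@H](C)CC(=O)OC)c(OC)cc2C)c(C)cc1OC | intermediate
10 | (3S,3′S)-3,3′-(4,4′-dimethoxy-6,6′-dimethyl-[1,1′-biphenyl]-3,3′-diyl)bis(butan-1-ol) | OCC[C@H](C)c1cc(-c2cc([C@@H](C)CCO)c(OC)cc2C)c(C)cc1OC | intermediate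
11 | (3S,3′S)-(4,4′-dimethoxy-6,6′-dimethyl-[1,1′-biphenyl]-3,3′-diyl)bis(butane-3,1-diyl) bis(4-methylbenzenesulfonate) | Cc1ccc(cc1)S(=O)(=O)OCC[C@H](C)c1cc(-c2cc([C@@H](C)CCOS(=O)(=O)c3ccc(C)cc3)c(OC)cc2C)c(C)cc1OC | intermediate
12 | 2-methylprop-1-enylmagnesium bromide | CC(C)=C[Mg]Br | starting material
13 | 4,4′-dimethoxy-2,2′-dimethyl-5,5′-bis[(2S)-6-methylhept-5-en-2-yl]-1,1′-biphenyl | CC(C)=CCC[C@H](C)c1cc(-c2cc([C@@H](C)CCC=C(C)C)c(OC)cc2C)c(C)cc1OC | intermediate
14 | 2,2′-dimethyl-5,5′-bis[(2S)-6-methylhept-5-en-2-yl]-[1,1′-biphenyl]-4,4′-diol | CC(C)=CCC[C@H](C)c1cc(-c2cc([C@@H](C)CCC=C(C)C)c(O)cc2C)c(C)cc1O | target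

**Step count.** Total: 8 steps. Longest linear sequence: 8 steps (1 to 14); Grignard reagent 12 is purchased.

**Steps most likely to fail**

Step 3. The second methyl transfer may stall, because methyl is the slowest Grignard reagent in this catalysis. Facial selectivity at one site may be insufficient, which would leave a meso diastereomer that is hard to remove because the two centres are far apart. The enolate may also open if the mixture warms before the quench. The fallback sets the stereocentres by hydride delivery to a 4-methylcoumarin instead of methyl delivery to a coumarin. It sets out from 1: von Pechmann condensation with ethyl acetoacetate in sulfuric or methanesulfonic acid should give 6-bromo-4,7-dimethyl-2H-chromen-2-one F1. The one-pot borylation–Suzuki protocol of step 2, through 4,7-dimethyl-6-(4,4,5,5-tetramethyl-1,3,2-dioxaborolan-2-yl)-2H-chromen-2-one F2, should then give 4,4′,7,7′-tetramethyl-2H,2′H-[6,6′-bichromene]-2,2′-dione F3. Copper hydride-catalysed asymmetric conjugate reduction of both enoates (Cu(OAc)2, DTBM-SEGPHOS of the required handedness, polymethylhydrosiloxane, t-BuOH, toluene) should deliver bis-lactone 7, where the route is rejoined at step 4.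

Step 7. The double coupling may stop after one arm, and base-induced elimination of the tosylate or oxidative homocoupling of the alkenyl Grignard reagent may consume material. The fallback reverses the polarity of the coupling and sets out from 11: Finkelstein exchange (NaI, acetone, reflux) should give 5,5′-bis[(2S)-4-iodobutan-2-yl]-4,4′-dimethoxy-2,2′-dimethyl-1,1′-biphenyl F4. Zinc insertion (activated Zn dust, LiCl, THF) should give the bis(alkylzinc iodide) F5. Palladium-catalysed Negishi coupling of F5 with 1-bromo-2-methylprop-1-ene (Pd(PPh3)4, THF, 50 °C) should give 13, where the route is rejoined at step 8.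

Step 1. The weakly activated bromophenol may be sulfonated or charred in hot sulfuric acid before it condenses, conversion may be low, and some cyclisation at the hindered ortho position may occur. The fallback builds the lactone from a salicylaldehyde and sets out from 1: magnesium-mediated ortho-formylation (MgCl2, Et3N, paraformaldehyde, MeCN, reflux) should give 5-bromo-2-hydroxy-4-methylbenzaldehyde F6. Wittig olefination with ethyl (triphenylphosphoranylidene)acetate in refluxing N,N-diethylaniline should pass through ethyl 3-(5-bromo-2-hydroxy-4-methylphenyl)prop-2-enoate F7, which lactonises in the same pot to 3, where the route is rejoined at step 2.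

**Further compounds**

F1 | step 3 | 6-bromo-4,7-dimethyl-2H-chromen-2-one | Cc1cc2OC(=O)C=C(C)c2cc1Br
F2 | step 3 | 4,7-dimethyl-6-(4,4,5,5-tetramethyl-1,3,2-dioxaborolan-2-yl)-2H-chromen-2-one | Cc1cc2OC(=O)C=C(C)c2cc1B1OC(C)(C)C(C)(C)O1
F3 | step 3 | 4,4′,7,7′-tetramethyl-2H,2′H-[6,6′-bichromene]-2,2′-dione | Cc1cc2OC(=O)C=C(C)c2cc1-c1cc2C(C)=CC(=O)Oc2cc1C
F4 | step 7 | 5,5′-bis[(2S)-4-iodobutan-2-yl]-4,4′-dimethoxy-2,2′-dimethyl-1,1′-biphenyl | ICC[C@H](C)c1cc(-c2cc([C@@H](C)CCI)c(OC)cc2C)c(C)cc1OC
F5 | step 7 | bis(alkylzinc iodide) from F4, [(3S,3′S)-(4,4′-dimethoxy-6,6′-dimethyl-[1,1′-biphenyl]-3,3′-diyl)bis(butane-3,1-diyl)]bis(iodozinc) | I[Zn]CC[C@H](C)c1cc(-c2cc([C@@H](C)CC[Zn]I)c(OC)cc2C)c(C)cc1OC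
F6 | step 1 | 5-bromo-2-hydroxy-4-methylbenzaldehyde | Cc1cc(O)c(C=O)cc1Br
F7 | step 1 | ethyl 3-(5-bromo-2-hydroxy-4-methylphenyl)prop-2-enoate (E/Z mixture) | CCOC(=O)C=Cc1cc(Br)c(C)cc1O
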